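## Retrosynthetic overview

- The target, (12E)-6α-angeloyloxylabda-12,14-dien-8α-ol, is cut at the C6 ester (last step, secondary over tertiary OH). It is also cut at C12=C13 and C14=C15, which come from two Wittig reactions on a C12 lactol.
- C5, C6, C8 and C9 all come from one α-face hydroboration of a 5,8(9)-diene. C9–C11 comes from a Negishi coupling at the C9 enol triflate, and C17 from enolate methylation of a C9 ketone.
- Structural feature: the C4–C5 bond of ring A ties the gem-dimethyl carbon C4 to the ring-fusion carbon C5, which also carries quaternary C10, so it is the most congested bond of the skeleton. C4 and C10 bear no hydrogen, so a C5 carbinol can lose water only towards C6, which gives the 5-ene needed for 5α-H and 6α-O.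
- That bond is made by adding a tertiary C4 radical, generated by hydrogen atom transfer to a homoprenyl alkene, to the C5 carbonyl of a cyclohexanone.
- Ring order: ring B is bought as 2-methylcyclohexane-1,3-dione and receives C10 by desymmetrisation; ring A is closed second, in the key step.

Key step: step 5

Numbering: labdane numbering is used throughout. In the monocyclic compounds, ring carbons C1/C2/C3 are labdane C5/C10/C9.

Assumption: the (R,R)-TsDPEN catalyst is taken to give the (R)-carbinol with hydride entering anti to the homoprenyl chain, as expected for 2-alkyl-2-methyl-1,3-diones; if the sense proves opposite the (S,S)-catalyst is used, and the C9 configuration itself does not matter because C9 is oxidised in step 8.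

## Route

Step 1
Reactants: 1 2-methylcyclohexane-1,3-dione
Product: 2 3-(2,2-dimethylhydrazinyl)-2-methylcyclohex-2-en-1-one (mono-dimethylhydrazone of 1, vinylogous hydrazide tautomer)
Conditions: Me2NNH2, p-TsOH (cat.), toluene, reflux, Dean–Stark
Reagents that add atoms: N,N-dimethylhydrazine, CN(C)N
Why: Hydrazone condensation stops at the stable vinylogous hydrazide, which masks one carbonyl and closes the O-alkylation channel that spoils direct alkylation of the free dione with unactivated halides.

Step 2
Reactants: 2 vinylogous hydrazide; 3 5-bromo-2-methylpent-2-ene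
Product: 6 2-methyl-2-(4-methylpent-3-en-1-yl)cyclohexane-1,3-dione, via potassium aza-enolate 4 (not isolated), via alkylated keto hydrazone 5 (not isolated)
Conditions: KH, THF, 0 °C; 3, NaI (cat.), rt to 45 °C; then Cu(OAc)2, H2O, rt
Reagents that add atoms: water, O; potassium hydride, [K+].[H-] (potassium is held only in 4)
Why: The aza-enolate of a keto dimethylhydrazone undergoes SN2 alkylation at carbon even with a primary homoallylic halide, and copper-assisted hydrolysis of the now unconjugated hydrazone releases the achiral, prochiral 2,2-disubstituted dione.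

Step 3
Reactants: 6 prochiral dione
Product: 7 (2R,3R)-3-hydroxy-2-methyl-2-(4-methylpent-3-en-1-yl)cyclohexan-1-one (OH cis to the homoprenyl chain, trans to the methyl)
Conditions: RuCl(p-cymene)[(R,R)-TsDPEN] (cat.), HCO2H/Et3N (5:2), CH2Cl2, rt
Reagents that add atoms: none
Why: Noyori asymmetric transfer hydrogenation desymmetrises the dione, the catalyst fixing the carbinol configuration and the substrate directing hydride anti to the longer chain, so that one enantiotopic carbonyl is reduced and quaternary C10 is set as R; the isolated alkene is inert, the second reduction is slower, and the minor diastereomer (epimeric at C10) must be removed by chromatography here because it would become the enantiomer once C9 is erased.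

Step 4
Reactants: 7 hydroxy ketone
Product: 8 (2R,3R)-3-(tert-butyldimethylsilyloxy)-2-methyl-2-(4-methylpent-3-en-1-yl)cyclohexan-1-one
Conditions: TBSOTf, 2,6-lutidine, CH2Cl2, 0 °C
Reagents that add atoms: tert-butyldimethylsilyl triflate, CC(C)(C)[Si](C)(C)OS(=O)(=O)C(F)(F)F
Why: Silyl triflate silylation covers the neopentyl secondary alcohol, which blocks retro-aldol opening and silane alcoholysis in step 5 and leaves the C5 carbinol as the only free hydroxyl in step 6.

Step 5
Reactants: 8 silyloxy ketone
Product: 9 9α-(tert-butyldimethylsilyloxy)-4,4,10β-trimethyl-cis-decalin-5β-ol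
Conditions: Fe(acac)3 (0.3 equiv), PhSiH3 (3 equiv), degassed EtOH, 60 °C
Reagents that add atoms: none
Why: Fe(acac)3 and PhSiH3 in ethanol form an iron hydride that hands a hydrogen atom to C3, the less substituted carbon of the only alkene, and leaves the tertiary C4 radical (Markovnikov metal-hydride hydrogen atom transfer). This nucleophilic radical attacks the C5 carbonyl carbon in a 6-exo-trig closure that forms C4–C5 and ring A, and the C5 alkoxyl radical is reduced and protonated (divalent iron, ethanol) before it can fragment, which pulls the reversible addition forward. The closest known reaction type is the iron-hydride reductive radical cyclisation of alkene-tethered cyclohexanones to fused tertiary decalinols. The one new stereocentre, C5, is governed by the C10 tether, which reaches the carbonyl from the α face on which the chain sits and should push oxygen to the β face, cis to the C10 methyl; the other epimer would serve equally because step 6 erases C5. The step needs hydrogen atom transfer to the alkene without ketone reduction, secured by the neutral conditions that spare ketone and silyl ether. It also needs six- rather than five-membered closure, secured because the radical site is C4, whereas polar (Prins-type) activation would bond C3; an early, loose radical transition state tolerates the two flanking quaternary carbons, and degassing prevents oxygen trapping of the radical.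

Step 6
Reactants: 9 decalinol
Product: 10 9α-(tert-butyldimethylsilyloxy)-4,4,10β-trimethyl-5(6)-octalin (the 5-ene)
Conditions: SOCl2, pyridine, 0 °C to rt
Reagents that add atoms: none
Why: Chlorosulfite formation and pyridine-induced E2 elimination can remove only a C6 hydrogen because C4 and C10 carry none, so the 5-ene is the single regioisomer, and the basic medium suppresses the Wagner–Meerwein methyl shifts that an acid-promoted dehydration would invite.

Step 7
Reactants: 10 silyl ether
Product: 11 4,4,10β-trimethyl-5(6)-octalin-9α-ol
Conditions: TBAF, THF, 60 °C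
Reagents that add atoms: none
Why: Fluoride desilylation is driven by the Si–F bond, and the hindered alkene is untouched.

Step 8
Reactants: 11 alcohol
Product: 12 (8aS)-5,5,8a-trimethyl-3,5,6,7,8,8a-hexahydronaphthalen-1(2H)-one (the 5-en-9-one)
Conditions: Dess–Martin periodinane, CH2Cl2, rt
Reagents that add atoms: none
Why: Dess–Martin oxidation converts the hindered secondary alcohol under mild conditions, and the β,γ-alkene cannot slip into conjugation because C10 is quaternary.

Step 9
Reactants: 12 ketone
Product: 14 8α-methyl-5-en-9-one (4,4,8α,10β-tetramethyl-5(6)-octalin-9-one), via lithium enolate 13 (not isolated)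
Conditions: LDA, THF, −78 °C; MeI, DMPU, −78 to 0 °C
Reagents that add atoms: iodomethane, CI; lithium diisopropylamide, [Li+].CC(C)[N-]C(C)C (lithium is held only in 13)
Why: Kinetic enolate alkylation has one possible regiochemistry because only C8 is enolisable, and iodomethane should enter anti to the 10β-methyl to give the equatorial 8α-methyl ketone, a configuration of no consequence since C8 becomes sp2 in step 10.

Step 10
Reactants: 14 methyl ketone
Product: 16 4,4,8,10β-tetramethyl-5,8(9)-hexalin-9-yl trifluoromethanesulfonate, via potassium enolate 15 (not isolated)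
Conditions: KHMDS, THF, −78 to 0 °C; PhNTf2, −78 °C to rt
Reagents that add atoms: N-phenylbis(trifluoromethanesulfonimide), O=S(=O)(N(c1ccccc1)S(=O)(=O)C(F)(F)F)C(F)(F)F; potassium hexamethyldisilazide, [K+].C[Si](C)(C)[N-][Si](C)(C)C (potassium is held only in 15)
Why: Enol triflate formation proceeds through the only available, tetrasubstituted enolate, as is routine for 2,2,6-trialkylcyclohexanones.

Step 11
Reactants: 16 enol triflate; 17 (1,3-dioxolan-2-ylmethyl)zinc bromide
Product: 18 12,12-(ethylenedioxy)-13,14,15,16-tetranorlabda-5,8(9)-diene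
Conditions: Pd(OAc)2 (cat.), SPhos (cat.), THF/NMP, 60 °C
Reagents that add atoms: none
Why: Negishi sp2–sp3 coupling forms C9–C11; triflates of the 2,6,6-trialkylcyclohexenyl type are proven cross-coupling partners, and the bulky biarylphosphine speeds reductive elimination ahead of β-elimination from the alkylpalladium intermediate.

Step 12
Reactants: 18 diene acetal
Product: 20 12,12-(ethylenedioxy)-13,14,15,16-tetranorlabdane-6α,8α-diol, via 6α,8α-bis(borane) 19 (not isolated)
Conditions: BH3·THF (excess), THF, 0 °C to rt; then NaOH, H2O2, 0 to 40 °C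
Reagents that add atoms: hydrogen peroxide, OO; borane (as BH3·THF), B (boron is held only in 19)
Why: Syn hydroboration–oxidation first takes the trisubstituted 5-ene, boron going to C6 and hydrogen to C5 on the α face because the axial 4β- and 10β-methyl groups close the β face, which creates the trans-decalin; the tetrasubstituted 8(9)-ene then accepts boron at C8 (C9 is shielded by quaternary C10) and hydrogen at C9, again anti to the 10β-methyl, in the manner of 1,2-dialkylcyclohexenes, and oxidation with retention delivers 5α-H, 6α-OH, 8α-OH (8β-methyl) and 9α-H.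

Step 13
Reactants: 20 diol acetal
Product: 21 8α,12-epoxy-13,14,15,16-tetranorlabdane-6α,12-diol (trans-fused five-membered lactol, both C12 anomers)
Conditions: p-TsOH·H2O (cat.), acetone/H2O, rt to 40 °C
Reagents that add atoms: water, O
Why: Acid-catalysed acetal hydrolysis frees the C12 aldehyde, which the 8α-hydroxyl captures as the lactol; the mild aqueous acid touches neither the tertiary carbinol nor any core stereocentre.

Step 14
Reactants: 21 lactol; 22 2-(triphenylphosphoranylidene)propanal
Product: 24 (12E)-6α,8α-dihydroxy-15-norlabd-12-en-14-al, via open-chain hydroxy aldehyde 23 (not isolated)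
Conditions: toluene, PhCO2H (cat.), 90 °C
Reagents that add atoms: none
Why: In this Wittig olefination the stabilised ylide intercepts the aldehyde tautomer of the lactol; α-branched stabilised ylides give the E-trisubstituted enal, which sets the 12E geometry, and the base-free medium keeps the tertiary 8-hydroxyl from adding to the enal.

Step 15
Reactants: 24 enal
Product: 25 (12E)-labda-12,14-diene-6α,8α-diol
Conditions: Ph3PCH3Br, KOtBu, THF, 0 °C; then 24, −78 to 0 °C
Reagents that add atoms: methyltriphenylphosphonium bromide, C[P+](c1ccccc1)(c1ccccc1)c1ccccc1.[Br-]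
Why: Wittig methylenation of the aldehyde is fast at low temperature, the ylide is too weak a base to deprotonate the two alcohols appreciably, and the C12=C13 geometry is not involved.

Step 16
Reactants: 25 diene diol; 26 angelic acid ((Z)-2-methylbut-2-enoic acid)
Product: 28 (12E)-6α-angeloyloxylabda-12,14-dien-8α-ol (CNP0582767.1), via mixed anhydride 27 (not isolated)
Conditions: 26, 2,4,6-trichlorobenzoyl chloride, Et3N, toluene, rt; then 25, 80 °C
Reagents that add atoms: 2,4,6-trichlorobenzoyl chloride, O=C(Cl)c1c(Cl)cc(Cl)cc1Cl (its acyl group is held only in 27)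
Why: Yamaguchi-type mixed-anhydride esterification without a nucleophilic catalyst is the established stereoretentive way to angelates (no addition–elimination path to the tiglate), and only the secondary equatorial 6α-hydroxyl is acylated while the tertiary 8α-hydroxyl stays free.

## Compound list

1 | 2-methylcyclohexane-1,3-dione | CC1C(=O)CCCC1=O | starting material
2 | 3-(2,2-dimethylhydrazinyl)-2-methylcyclohex-2-en-1-one | CC1=C(NN(C)C)CCCC1=O | intermediate
3 | 5-bromo-2-methylpent-2-ene | CC(C)=CCCBr | starting material
4 | potassium aza-enolate of 2 | CC1=C([N-]N(C)C)CCCC1=O.[K+] | intermediate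
5 | 3-(dimethylhydrazono)-2-methyl-2-(4-methylpent-3-en-1-yl)cyclohexan-1-one (racemic) | CC(C)=CCCC1(C)C(=O)CCCC1=NN(C)C | intermediate
6 | 2-methyl-2-(4-methylpent-3-en-1-yl)cyclohexane-1,3-dione | CC(C)=CCCC1(C)C(=O)CCCC1=O | intermediate
7 | (2R,3R)-3-hydroxy-2-methyl-2-(4-methylpent-3-en-1-yl)cyclohexan-1-one | CC(C)=CCC[C@@]1(C)C(=O)CCC[C@H]1O | intermediate
8 | (2R,3R)-3-(tert-butyldimethylsilyloxy)-2-methyl-2-(4-methylpent-3-en-1-yl)cyclohexan-1-one | CC(C)=CCC[C@@]1(C)C(=O)CCC[C@H]1O[Si](C)(C)C(C)(C)C | intermediate
9 | 9α-(tert-butyldimethylsilyloxy)-4,4,10β-trimethyl-cis-decalin-5β-ol | CC(C)(C)[Si](C)(C)O[C@H]1[C@@]2(C)CCCC(C)(C)[C@@]2(O)CCC1 | intermediate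
10 | 9α-(tert-butyldimethylsilyloxy)-4,4,10β-trimethyl-5(6)-octalin | CC(C)(C)[Si](C)(C)O[C@H]1[C@@]2(C)CCCC(C)(C)C2=CCC1 | intermediate
11 | 4,4,10β-trimethyl-5(6)-octalin-9α-ol | O[C@H]1[C@@]2(C)CCCC(C)(C)C2=CCC1 | intermediate
12 | (8aS)-5,5,8a-trimethyl-3,5,6,7,8,8a-hexahydronaphthalen-1(2H)-one | O=C1[C@@]2(C)CCCC(C)(C)C2=CCC1 | intermediate
13 | lithium 8(9)-enolate of 12 | [Li+].[O-]C1[C@@]2(C)CCCC(C)(C)C2=CCC=1 | intermediate
14 | 4,4,8α,10β-tetramethyl-5(6)-octalin-9-one | O=C1[C@@]2(C)CCCC(C)(C)C2=CC[C@H]1C | intermediate
15 | potassium 8(9)-enolate of 14 | [K+].[O-]C1[C@@]2(C)CCCC(C)(C)C2=CCC=1C | intermediate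
16 | 4,4,8,10β-tetramethyl-5,8(9)-hexalin-9-yl triflate | CC1=C(OS(=O)(=O)C(F)(F)F)[C@@]2(C)CCCC(C)(C)C2=CC1 | intermediate
17 | (1,3-dioxolan-2-ylmethyl)zinc bromide | Br[Zn]CC1OCCO1 | starting material
18 | 12,12-(ethylenedioxy)-13,14,15,16-tetranorlabda-5,8(9)-diene | CC1=C(CC3OCCO3)[C@@]2(C)CCCC(C)(C)C2=CC1 | intermediate
19 | 6α,8α-bis(boranyl)-12,12-(ethylenedioxy)-13,14,15,16-tetranorlabdane | O3CCOC3C[C@@H]1[C@@]2(C)CCCC(C)(C)[C@@H]2[C@@H](B)C[C@@]1(C)B | intermediate
20 | 12,12-(ethylenedioxy)-13,14,15,16-tetranorlabdane-6α,8α-diol | O3CCOC3C[C@@H]1[C@@]2(C)CCCC(C)(C)[C@@H]2[C@@H](O)C[C@@]1(C)O | intermediate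
21 | 8α,12-epoxy-13,14,15,16-tetranorlabdane-6α,12-diol (lactol, C12 anomers) | OC1C[C@@H]2[C@@]3(C)CCCC(C)(C)[C@@H]3[C@@H](O)C[C@@]2(C)O1 | intermediate
22 | 2-(triphenylphosphoranylidene)propanal | CC(C=O)=P(c1ccccc1)(c1ccccc1)c1ccccc1 | starting material
23 | 6α,8α-dihydroxy-13,14,15,16-tetranorlabdan-12-al | O=CC[C@@H]1[C@@]2(C)CCCC(C)(C)[C@@H]2[C@@H](O)C[C@@]1(C)O | intermediate
24 | (12E)-6α,8α-dihydroxy-15-norlabd-12-en-14-al | O=C/C(C)=C/C[C@@H]1[C@@]2(C)CCCC(C)(C)[C@@H]2[C@@H](O)C[C@@]1(C)O | intermediate
25 | (12E)-labda-12,14-diene-6α,8α-diol | C=C/C(C)=C/C[C@@H]1[C@@]2(C)CCCC(C)(C)[C@@H]2[C@@H](O)C[C@@]1(C)O | intermediate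
26 | angelic acid | C/C=C(/C)C(=O)O | starting material
27 | angelic 2,4,6-trichlorobenzoic anhydride | C/C=C(/C)C(=O)OC(=O)c1c(Cl)cc(Cl)cc1Cl | intermediate
28 | (12E)-6α-angeloyloxylabda-12,14-dien-8α-ol | C=C/C(C)=C/C[C@@H]1[C@@]2(C)CCCC(C)(C)[C@@H]2[C@@H](OC(=O)/C(C)=C\C)C[C@@]1(C)O | target

Total step count: 16. Longest linear sequence: 16 steps (from 1).

## Steps most likely to fail

**Step 5.**
- Risk: addition of the tertiary radical to the crowded carbonyl may be outrun by plain reduction of the radical, or undone by β-scission of the alkoxyl radical before it is quenched.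
- The fallback keeps the C4–C5 bond but generates the radical from an epoxide and traps the alkoxyl radical with titanium. It sets out from 8 and returns at 9.
- mCPBA converts the alkene into the 3,4-epoxide F1 (either C3 epimer serves).
- Cp2TiCl, made from Cp2TiCl2 and Mn in THF, opens F1 by electron transfer to the same tertiary C4 radical.
- That radical adds to the C5 ketone, and a second trivalent titanium captures the oxygen radical at once. This is the known titanocene epoxide–carbonyl radical cyclisation, and it gives the 3,5-diol F2.
- Only the secondary C3 hydroxyl is converted (NaH, CS2, MeI) into the S-methyl xanthate F3.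
- Barton–McCombie deoxygenation (Bu3SnH, AIBN, toluene, heat) removes the xanthate to give 9.

**Step 12.**
- Risk: the tetrasubstituted 8(9)-alkene may take up borane too slowly. That would leave time for migration of the tertiary borane, for borane attack on the acetal, or for loss of regio- and facial control.
- The fallback sets C8–O by epoxidation and C9–H by hydrogenation. It sets out from 16 and returns at 21.
- Palladium-catalysed coupling of 16 with the Reformatsky reagent (2-ethoxy-2-oxoethyl)zinc bromide (Pd(OAc)2, SPhos) gives the ethyl dienyl acetate F4.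
- One equivalent of BH3·THF at 0 °C followed by NaBO3 addresses only the trisubstituted 5-ene and gives the 6α-alcohol F5, now a trans-decalin.
- mCPBA epoxidises the electron-rich 8(9)-alkene anti to the 10β-methyl to give the 8α,9α-epoxy ester F6.
- DBU opens the epoxide by E1cB elimination from C11, and the released 8α-alkoxide lactonises to the butenolide F7.
- Hydrogenation over Pd/C occurs from the α face, since the axial methyl groups on C8 and C10 close the β face. This gives the 6α-hydroxy lactone F8.
- DIBAL-H in CH2Cl2 at −78 °C reduces F8 to lactol 21.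

**Step 11.**
- Risk: oxidative addition and transmetalation at the doubly flanked triflate may be slow. β-Hydride or β-alkoxide elimination from the alkylpalladium species would then lead to loss of the triflate by reduction.
- The fallback uses an allyl transfer that has no such elimination path. It sets out from 16 and returns at 18.
- Stille coupling with allyltributylstannane (Pd(PPh3)4, LiCl, THF, reflux) gives the 9-allyl triene F9.
- OsO4 (cat.)/NMO and then NaIO4 (Lemieux–Johnson-type cleavage) act on the unhindered monosubstituted alkene only and give the C12 aldehyde F10.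
- Ethylene glycol with PPTS in refluxing benzene converts F10 into acetal 18.

## Further compounds

F1 | step 5 | (2R,3R)-3-(tert-butyldimethylsilyloxy)-2-[2-(3,3-dimethyloxiran-2-yl)ethyl]-2-methylcyclohexan-1-one | CC2(C)OC2CC[C@@]1(C)C(=O)CCC[C@H]1O[Si](C)(C)C(C)(C)C
F2 | step 5 | 9α-(tert-butyldimethylsilyloxy)-4,4,10β-trimethyl-cis-decalin-3,5β-diol | CC(C)(C)[Si](C)(C)O[C@H]1[C@@]2(C)CCC(O)C(C)(C)[C@@]2(O)CCC1
F3 | step 5 | C3 O-(S-methyl dithiocarbonate) of F2 | CC(C)(C)[Si](C)(C)O[C@H]1[C@@]2(C)CCC(OC(=S)SC)C(C)(C)[C@@]2(O)CCC1
F4 | step 12 | ethyl 13,14,15,16-tetranorlabda-5,8(9)-dien-12-oate | CC1=C(CC(=O)OCC)[C@@]2(C)CCCC(C)(C)C2=CC1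
F5 | step 12 | ethyl 6α-hydroxy-13,14,15,16-tetranorlabd-8(9)-en-12-oate | CC1=C(CC(=O)OCC)[C@@]2(C)CCCC(C)(C)[C@@H]2[C@@H](O)C1
F6 | step 12 | ethyl 8α,9α-epoxy-6α-hydroxy-13,14,15,16-tetranorlabdan-12-oate | C[C@]12O[C@@]1(CC(=O)OCC)[C@@]3(C)CCCC(C)(C)[C@@H]3[C@@H](O)C2
F7 | step 12 | 6α-hydroxy-13,14,15,16-tetranorlabd-9(11)-en-12,8α-olide (butenolide) | O=C1C=C2[C@@]3(C)CCCC(C)(C)[C@@H]3[C@@H](O)C[C@@]2(C)O1
F8 | step 12 | 6α-hydroxy-13,14,15,16-tetranorlabdan-12,8α-olide | O=C1C[C@@H]2[C@@]3(C)CCCC(C)(C)[C@@H]3[C@@H](O)C[C@@]2(C)O1
F9 | step 11 | 9-allyl-4,4,8,10β-tetramethyl-5,8(9)-hexalin | CC1=C(CC=C)[C@@]2(C)CCCC(C)(C)C2=CC1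
F10 | step 11 | 13,14,15,16-tetranorlabda-5,8(9)-dien-12-al | CC1=C(CC=O)[C@@]2(C)CCCC(C)(C)C2=CC1
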